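You cannot keep the target in these flasks for good: step 4 ends at 29 isomer of the product to one target, so at equilibrium target holds 3.33 % of that pair.

    substrate → open intermediate (k1 = 0.00237 min⁻¹)
    partner + open intermediate → target (k2 = 0.0866 L mol⁻¹ min⁻¹)
    2 open intermediate → homo product (k3 = 0.110 L mol⁻¹ min⁻¹)
    target ⇌ isomer of the product (K4 = 29, k4 = 0.00400 min⁻¹)
    open intermediate + capture agent → trapped intermediate (k5 = 0.00207 L mol⁻¹ min⁻¹)

- delta: substrate 0.96 M; partner 1.01 M; capture agent 0.0480 M; time 5.0 h
- gamma: substrate 0.96 M; partner 1.01 M; capture agent 0.0480 M; time 10 h

- percentages count the substrate that a species holds: one homo product counts as two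
- a doubled species enters its step squared and goes two at a time
- run time (delta): 5.0 h

* which of the two there is more of at the end, delta (target / isomer of the product)
* which of the two there is more of at the end, gamma (target / isomer of the product)
* how much target is there at the end, in percent of the substrate charged: delta
* how much target is there at the end, in percent of the substrate charged: gamma

The end state is therefore clear, and the question is how far along the way each flask stands, which I reckon here from rates. Target starts at 0.137 M h⁻¹, the rate at which substrate opens, because the open intermediate goes on by step 2 with a half-life of 0.13 h, far shorter than the substrate's 4.9 h. Two things slow the net gain. The feed falls with the substrate, by a factor 0.491 at 5.0 h and 0.241 at 10 h. The drain to the isomer grows with target, whose lifetime by this step is 4.17 h; I drop the return, whose constant is 29 times smaller.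

Together they leave a net gain of 0.0250 of the starting rate at 5.0 h, and at 10 h a net loss of 0.128 of it. The gain vanishes at the peak time, ln(k4/k1)/(k4−k1), the moment when falling feed equals rising drain, 5.35 h. Summing the rates gives target 27.6 % in delta, ahead of the isomer at 23.3 %. In gamma it gives target 21.9 %, behind the isomer at 54.0 %. Neither figure counts the homo product, so I expect both to stand high.

The forecast names target for delta and isomer of the product for gamma, with target at 24.5 % (22.5 % to 26.5 %) and 20.5 % (18.5 % to 22.5 %), lower than my figures. Its grounds are that “target peaks and still narrowly leads at 5 h”.

The simulation gives more target in delta, target 25.3 % against isomer 20.0 %, and more isomer of the product in gamma, target 21.0 % against isomer 47.4 %, inside the forecast's ranges and with both leaders as named. In delta, target, the kinetic product, equals the isomer, the thermodynamic one, at 5.91 h, later than the reading at 5.0 h. Delta is read just before my reckoned peak time of 5.35 h. Read at 12 h, which is 2.24 peak times, the same flask holds target 18.0 % and isomer 55.9 %.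

The rate constants are made up; the rest is arithmetic.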